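## Plan

1. Cuts in the target: the O-acetyl group (back to a silyl ether), C12–C13 (sp3–sp2 Suzuki–Miyaura coupling) and C11=C12 (methylenation). This leaves a bicyclic C11 aldehyde.
2. Enabling feature: ring B is a 3-methylenecyclohexene, with C6=C7 inside the ring and C8=C17 exocyclic. It is framed by C5–H, the methyl-bearing quaternary C10 and the methine C9. This is the adduct pattern of a vinylallene (C5=C6–C7=C8=C17) with a trisubstituted alkene (C9=C10), so C5–C10 and C8–C9 are cut together and both rings open to an acyclic allenyl trienal.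
3. The open chain is cut at C6–C7 (Stille), C5=C6 (Takai) and C4–C18 (1,2-shift in an epoxy silyl ether). C1–C5, C9 and C10 come from hepta-1,6-diyne, which is elaborated in two directions.
4. Forward order: chain assembly (steps 1–9), rings A and B together in one cycloaddition (step 10), side chain (steps 11–13), silyl-to-acetate exchange (steps 14–15).
5. Stereochemistry: C4 comes from a Sharpless epoxidation followed by a stereospecific migration. C5, C9 and C10 come from the cycloaddition (E enal, formyl-endo approach, facial bias from C4). The E alkenes come from syn-carboalumination, Takai olefination and stereoretentive couplings.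

Key step: step 10

Remark on numbering: labdane numbering is used (C18 = CH2O carbon on C4, C19 = methyl on C4, C20 = methyl on C10, C17 = exocyclic CH2). The target SMILES decodes as (4S,5S,9R,10S), a trans-decalin. C19, C20 and the C9 side chain lie on one face; H-5, H-9 and C18 lie on the other, so the CH2OAc group is equatorial.

Assumption: the 1,2-shift of step 5 is taken to run anti to the breaking C4–O bond (inversion at C4), as is the rule for this class of rearrangement. This is why the D-(−)-tartrate is used in step 3.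

## Route

**Step 1**
Reactants: 1 hepta-1,6-diyne
Product: 3 diethyl (2E,7E)-3,7-dimethylnona-2,7-dienedioate, via bis(dimethylalanyl)diene 2 (not isolated)
Conditions: Me3Al (6 equiv), Cp2ZrCl2 (0.5 equiv), CH2Cl2, 0 °C to rt; volatiles off; ClCO2Et (5 equiv), CH2Cl2, 0 °C to rt
Reagents that add atoms: trimethylaluminium, C[Al](C)C; ethyl chloroformate, CCOC(=O)Cl
Why: Zirconium-catalysed methylalumination (Negishi carboalumination) adds CH3 and Al syn to each terminal alkyne with Al on the terminal carbon, and the alkenylalanes are acylated by the chloroformate with retention, so both trisubstituted enoates should form as E isomers.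

**Step 2**
Reactants: 3 diethyl (2E,7E)-3,7-dimethylnona-2,7-dienedioate
Product: 4 ethyl (2E,7E)-9-hydroxy-3,7-dimethylnona-2,7-dienoate
Conditions: i-Bu2AlH (2.0 equiv), CH2Cl2, −78 °C; aq. potassium sodium tartrate
Reagents that add atoms: none
Why: This is the 1,2-reduction of an enoate to the allylic alcohol with i-Bu2AlH; the two ester ends are identical and remote, so a statistical mixture is expected, but diester, hydroxy ester and diol differ strongly in polarity, so 4 should be separable and recovered 3 can be resubmitted.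

**Step 3**
Reactants: 4 ethyl (2E,7E)-9-hydroxy-3,7-dimethylnona-2,7-dienoate
Product: 5 ethyl (2E)-6-[(2R,3R)-3-(hydroxymethyl)-2-methyloxiran-2-yl]-3-methylhex-2-enoate
Conditions: Ti(OiPr)4 (10 mol %), D-(−)-diisopropyl tartrate (12 mol %), t-BuOOH (2 equiv, decane), 4 Å molecular sieves, CH2Cl2, −20 °C
Reagents that add atoms: tert-butyl hydroperoxide, CC(C)(C)OO
Why: The Katsuki–Sharpless asymmetric epoxidation is directed by the free allylic hydroxyl, so only C4=C5 reacts while the electron-poor enoate stays untouched, and with the D-(−)-tartrate an (E)-3,3-disubstituted allylic alcohol of the geraniol type should give the (2R,3R)-epoxide, which fixes the configuration at C4.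

**Step 4**
Reactants: 5 epoxy alcohol
Product: 6 ethyl (2E)-6-[(2R,3R)-3-{[(tert-butyldiphenylsilyl)oxy]methyl}-2-methyloxiran-2-yl]-3-methylhex-2-enoate
Conditions: TBDPSCl (1.2 equiv), imidazole (2.5 equiv), DMF, 0 °C to rt
Reagents that add atoms: tert-butyldiphenylsilyl chloride, CC(C)(C)[Si](Cl)(c1ccccc1)c1ccccc1
Why: This is a routine silylation of a primary alcohol, and TBDPS is chosen because it withstands aluminium Lewis acids, hydride and aqueous base and later serves as the large group on C4.

**Step 5**
Reactants: 6 epoxy silyl ether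
Product: 7 ethyl (2E,7R)-7-{[(tert-butyldiphenylsilyl)oxy]methyl}-3,7-dimethyl-8-oxooct-2-enoate
Conditions: methylaluminium bis(4-bromo-2,6-di-tert-butylphenoxide) (MABR, 2.5 equiv, from Me3Al and 2 equiv of the phenol), CH2Cl2, −78 °C
Reagents that add atoms: none
Why: In this semipinacol-type rearrangement of an epoxy silyl ether to a β-silyloxy aldehyde the bulky aluminium Lewis acid opens the epoxide at tertiary C4 while the silyloxymethyl group shifts from C5 to C4 anti to the leaving oxygen, so the C4–C18 bond forms with clean inversion to the (R)-quaternary centre, the enoate alkene is too electron-poor to intercept the cationic carbon, and the excess reagent covers binding to the ester.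

**Step 6**
Reactants: 7 quaternary aldehyde
Product: 8 ethyl (2E,7S,8E)-7-{[(tert-butyldiphenylsilyl)oxy]methyl}-9-iodo-3,7-dimethylnona-2,8-dienoate
Conditions: CrCl2 (8 equiv), CHI3 (2.5 equiv), THF, 0 °C to rt
Reagents that add atoms: iodoform, IC(I)I
Why: In the Takai olefination the gem-dichromium reagent adds only to the aldehyde and eliminates to the E iodoalkene, a preference that the α-quaternary carbon should reinforce, while the enoate and silyl ether are inert to divalent chromium and C4 cannot epimerise.

**Step 7**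
Reactants: 8 iodo dienoate
Product: 9 (2E,7S,8E)-7-{[(tert-butyldiphenylsilyl)oxy]methyl}-9-iodo-3,7-dimethylnona-2,8-dien-1-ol
Conditions: i-Bu2AlH (2.5 equiv), CH2Cl2, −78 °C; aq. potassium sodium tartrate
Reagents that add atoms: none
Why: This is the 1,2-reduction of the enoate with i-Bu2AlH, and at low temperature the alkenyl iodide and the silyl ether are not attacked and the alkene geometry is retained.

**Step 8**
Reactants: 9 allylic alcohol
Product: 10 (2E,7S,8E)-7-{[(tert-butyldiphenylsilyl)oxy]methyl}-9-iodo-3,7-dimethylnona-2,8-dienal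
Conditions: MnO2 (20 equiv), CH2Cl2, rt
Reagents that add atoms: none
Why: MnO2 oxidises allylic alcohols selectively under neutral conditions, which should preserve the E geometry of the β,β-disubstituted enal and leave the iodoalkene untouched.

**Step 9**
Reactants: 10 iodo dienal; 11 allenyltributylstannane
Product: 12 (2E,7S,8E)-7-{[(tert-butyldiphenylsilyl)oxy]methyl}-3,7-dimethyldodeca-2,8,10,11-tetraenal
Conditions: Pd2(dba)3 (2.5 mol %), AsPh3 (20 mol %), degassed DMF, rt, dark
Reagents that add atoms: allenyltributylstannane (11), C=C=C[Sn](CCCC)(CCCC)CCCC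
Why: In this Stille coupling zerovalent palladium inserts into the C6–I bond with retention, the allenyl group passes from tin to palladium and reductive elimination joins C6 to C7, so the E alkene is kept and the terminal allene arrives intact under neutral conditions that spare the enal.

**Step 10**
Reactants: 12 acyclic vinylallene enal
Product: 13 (1R,4aS,5S,8aR)-5-{[(tert-butyldiphenylsilyl)oxy]methyl}-5,8a-dimethyl-2-methylidene-1,2,4a,5,6,7,8,8a-octahydronaphthalene-1-carbaldehyde (labdane locants 4S,5S,9R,10R)
Conditions: Me2AlCl (1.5 equiv), CH2Cl2 (0.01 M), −78 to −20 °C; Et3N then aq. NaHCO3 at −78 °C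
Reagents that add atoms: none
Why: Me2AlCl binds the formyl oxygen, lowers the enal LUMO and sets off a concerted, asynchronous [4+2] cycloaddition with C5=C6–C7=C8 as the four-electron and C9=C10 as the two-electron partner; the closest known reactions are the aluminium-Lewis-acid-promoted type 1 intramolecular Diels–Alder reactions of 2,8,10-trienals to trans-decalins and the intramolecular cycloadditions of vinylallenes to 3-methylenecyclohexenes. Ring B closes as the new cyclohexene (bonds C5–C10 and C8–C9, new alkene C6=C7), and ring A closes in the same event in the fused mode, because the four-carbon tether C1–C4 links diene terminus C5 to dienophile carbon C10. At C9 and C10, suprafacial addition to the E enal keeps the C20 methyl and the formyl group cis. At C5 relative to C10, the formyl-endo transition state of the E diene and E dienophile, reinforced by the Lewis acid, places H-5 trans to C20 and so gives the trans-decalin. The absolute sense comes from C4: in the chair-like tether one C4 substituent must point to the diene face that the dienophile approaches, next to the incoming C20, and the methyl group should take this axial site while the CH2OTBDPS arm stays on the open face and ends up equatorial. The step needs endo, facial and site selectivity, secured respectively by the complexed formyl group, by the size difference at C4 (the weakest element) and by the allene itself, whose C8=C17 π bond lies orthogonal to the diene and survives as the exocyclic methylene while the unsubstituted sp carbon C8 eases the approach that builds quaternary C10.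

**Step 11**
Reactants: 13 bicyclic dienyl aldehyde
Product: 14 (4S,5S,9R,10S)-18-(tert-butyldiphenylsilyloxy)-13,14,15,16-tetranorlabda-6,8(17),11-triene (13 with CH=CH2 in place of CHO)
Conditions: Ph3PCH3Br (1.5 equiv), KN(SiMe3)2 (1.4 equiv), THF, 0 °C; then 13, −78 to 0 °C
Reagents that add atoms: methyltriphenylphosphonium bromide, C[P+](c1ccccc1)(c1ccccc1)c1ccccc1.[Br-]
Why: In this Wittig methylenation the small, very reactive ylide, pre-formed without excess base, should add to the hindered formyl group at low temperature faster than it deprotonates C9, so the equatorial C9 configuration and the unconjugated C8=C17 bond are kept.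

**Step 12**
Reactants: 15 methyl acetoacetate
Product: 17 methyl (2E)-3-{[(trifluoromethyl)sulfonyl]oxy}but-2-enoate, via tetramethylammonium enolate 16 (not isolated)
Conditions: Tf2O (1.3 equiv), aq. Me4NOH, hexanes, 5–10 °C
Reagents that add atoms: triflic anhydride, O=S(=O)(OS(=O)(=O)C(F)(F)F)C(F)(F)F
Why: This is an O-triflation of a β-keto ester enolate under two-phase Schotten–Baumann-type conditions, and the non-coordinating Me4N+ ion cannot chelate the two oxygens, so the extended enolate with the oxide trans to the ester is trapped and the E enol triflate should result.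

**Step 13**
Reactants: 14 triene; 17 (E)-enol triflate
Product: 19 methyl (4S,5S,9R,10S,13E)-18-(tert-butyldiphenylsilyloxy)labda-6,8(17),13-trien-15-oate, via B-alkyl-9-BBN adduct 18 (not isolated)
Conditions: 9-BBN-H (1.3 equiv), THF, 0 °C to rt; then 17 (1.3 equiv), PdCl2(dppf) (5 mol %), aq. K3PO4 (3 equiv), DMF, rt
Reagents that add atoms: enol triflate (17), C/C(OS(=O)(=O)C(F)(F)F)=C\C(=O)OC
Why: 9-BBN should hydroborate the only monosubstituted alkene, with boron on C12, far faster than the 1,1-disubstituted end of the conjugated diene, and the B-alkyl Suzuki–Miyaura coupling with the electron-poor enol triflate forms C12–C13 with retention, so C13=C14 is E.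

**Step 14**
Reactants: 19 silyl-protected labdatrienoate
Product: 20 methyl (4S,5S,9R,10S,13E)-18-hydroxylabda-6,8(17),13-trien-15-oate
Conditions: Bu4NF (2 equiv), THF, rt to 40 °C
Reagents that add atoms: none
Why: This is a fluoride-driven cleavage of the Si–O bond, and the methyl enoate and the acid-sensitive exocyclic diene are not affected by these non-acidic conditions.

**Step 15**
Reactants: 20 primary neopentylic alcohol
Product: 21 CNP0148290.1, methyl (4S,5S,9R,10S,13E)-18-acetoxylabda-6,8(17),13-trien-15-oate
Conditions: Ac2O (3 equiv), pyridine, DMAP (cat.), CH2Cl2, rt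
Reagents that add atoms: acetic anhydride, CC(=O)OC(C)=O
Why: DMAP-catalysed acetylation handles hindered primary alcohols under mild basic conditions that touch no stereocentre and no alkene.

## Compound list

1 | hepta-1,6-diyne | C#CCCCC#C | starting material
2 | (1E,6E)-(2,6-dimethylhepta-1,6-diene-1,7-diyl)bis(dimethylalane) | C[Al](C)/C=C(C)/CCC/C(C)=C/[Al](C)C | intermediate
3 | diethyl (2E,7E)-3,7-dimethylnona-2,7-dienedioate | CCOC(=O)/C=C(C)/CCC/C(C)=C/C(=O)OCC | intermediate
4 | ethyl (2E,7E)-9-hydroxy-3,7-dimethylnona-2,7-dienoate | CCOC(=O)/C=C(C)/CCC/C(C)=C/CO | intermediate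
5 | ethyl (2E)-6-[(2R,3R)-3-(hydroxymethyl)-2-methyloxiran-2-yl]-3-methylhex-2-enoate | OC[C@H]1O[C@]1(C)CCC/C(C)=C/C(=O)OCC | intermediate
6 | TBDPS ether of 5 | CC(C)(C)[Si](c1ccccc1)(c1ccccc1)OC[C@H]1O[C@]1(C)CCC/C(C)=C/C(=O)OCC | intermediate
7 | ethyl (2E,7R)-7-(TBDPS-oxymethyl)-3,7-dimethyl-8-oxooct-2-enoate | O=C[C@@](C)(CO[Si](c1ccccc1)(c1ccccc1)C(C)(C)C)CCC/C(C)=C/C(=O)OCC | intermediate
8 | ethyl (2E,7S,8E)-7-(TBDPS-oxymethyl)-9-iodo-3,7-dimethylnona-2,8-dienoate | I/C=C/[C@@](C)(CO[Si](c1ccccc1)(c1ccccc1)C(C)(C)C)CCC/C(C)=C/C(=O)OCC | intermediate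
9 | (2E,7S,8E)-7-(TBDPS-oxymethyl)-9-iodo-3,7-dimethylnona-2,8-dien-1-ol | I/C=C/[C@@](C)(CO[Si](c1ccccc1)(c1ccccc1)C(C)(C)C)CCC/C(C)=C/CO | intermediate
10 | (2E,7S,8E)-7-(TBDPS-oxymethyl)-9-iodo-3,7-dimethylnona-2,8-dienal | I/C=C/[C@@](C)(CO[Si](c1ccccc1)(c1ccccc1)C(C)(C)C)CCC/C(C)=C/C=O | intermediate
11 | allenyltributylstannane | C=C=C[Sn](CCCC)(CCCC)CCCC | starting material
12 | (2E,7S,8E)-7-(TBDPS-oxymethyl)-3,7-dimethyldodeca-2,8,10,11-tetraenal | C=C=C/C=C/[C@@](C)(CO[Si](c1ccccc1)(c1ccccc1)C(C)(C)C)CCC/C(C)=C/C=O | intermediate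
13 | (1R,4aS,5S,8aR)-5-(TBDPS-oxymethyl)-5,8a-dimethyl-2-methylidene-1,2,4a,5,6,7,8,8a-octahydronaphthalene-1-carbaldehyde | C=C1C=C[C@@H]2[C@@](C)(CO[Si](c3ccccc3)(c3ccccc3)C(C)(C)C)CCC[C@@]2(C)[C@@H]1C=O | intermediate
14 | (4S,5S,9R,10S)-18-(TBDPS-oxy)-13,14,15,16-tetranorlabda-6,8(17),11-triene | C=C1C=C[C@@H]2[C@@](C)(CO[Si](c3ccccc3)(c3ccccc3)C(C)(C)C)CCC[C@@]2(C)[C@@H]1C=C | intermediate
15 | methyl acetoacetate | COC(=O)CC(C)=O | starting material
16 | tetramethylammonium (2E)-4-methoxy-4-oxobut-2-en-2-olate | C/C([O-])=C\C(=O)OC.C[N+](C)(C)C | intermediate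
17 | methyl (2E)-3-(trifluoromethylsulfonyloxy)but-2-enoate | C/C(OS(=O)(=O)C(F)(F)F)=C\C(=O)OC | intermediate
18 | 9-[(4S,5S,9R,10S)-18-(TBDPS-oxy)-13,14,15,16-tetranorlabda-6,8(17)-dien-12-yl]-9-borabicyclo[3.3.1]nonane | C=C1C=C[C@@H]2[C@@](C)(CO[Si](c3ccccc3)(c3ccccc3)C(C)(C)C)CCC[C@@]2(C)[C@@H]1CCB1C2CCCC1CCC2 | intermediate
19 | methyl (4S,5S,9R,10S,13E)-18-(TBDPS-oxy)labda-6,8(17),13-trien-15-oate | C=C1C=C[C@@H]2[C@@](C)(CO[Si](c3ccccc3)(c3ccccc3)C(C)(C)C)CCC[C@@]2(C)[C@@H]1CC/C(C)=C/C(=O)OC | intermediate
20 | methyl (4S,5S,9R,10S,13E)-18-hydroxylabda-6,8(17),13-trien-15-oate | C=C1C=C[C@@H]2[C@@](C)(CO)CCC[C@@]2(C)[C@@H]1CC/C(C)=C/C(=O)OC | intermediate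
21 | CNP0148290.1, methyl (4S,5S,9R,10S,13E)-18-acetoxylabda-6,8(17),13-trien-15-oate | C=C1C=C[C@@H]2[C@@](C)(COC(C)=O)CCC[C@@]2(C)[C@@H]1CC/C(C)=C/C(=O)OC | target

## Step count and risks

Total step count: 15. Longest linear sequence: 14 (steps 1–11 and 13–15). Step 12 is a one-step side branch.

**Step 10 (cycloaddition).**
- Bond formation between the neopentylic C5 and the fully substituted C10 may be slow. Lewis-acid-induced oligomerisation of the vinylallene or E/Z drift of the enal could then overtake it.
- Facial discrimination by C4 may be poor, because CH3 and CH2OSi differ only beyond their first atom.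
- The fallback keeps the same disconnection but hands activation and facial control to a covalently bound controller. It sets out from 8 and returns at 13.
- Saponification of 8 (LiOH, THF–MeOH–H2O) would give the carboxylic acid F1.
- Pivaloyl chloride and Et3N would give the mixed pivalic anhydride F2.
- (R)-4-Benzyl-1,3-oxazolidin-2-one with LiCl and Et3N would give the N-enoyl imide F3.
- Stille coupling with 11, as in step 9, gives the vinylallene imide F4.
- With more than one equivalent of Me2AlCl the two imide carbonyls chelate a cationic aluminium centre. This makes a much stronger dienophile, and the benzyl group shields the Si face of C9, so the diene should add to the Re face whatever the bias of C4. The carbonyl-endo mode then gives the trans-decalin imide F5.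
- LiBH4 (Et2O, MeOH) releases the auxiliary and gives the C11 alcohol F6.
- Dess–Martin periodinane oxidises F6 back to 13.

**Step 9 (allenyl transfer).**
- Transfer of the group from tin through its propargyl terminus, homocoupling, or palladium-induced oligomerisation of the newly formed vinylallene may erode the coupling.
- The fallback builds the allene by reductive transposition instead of by transfer. It sets out from 8 and returns at 12.
- Sonogashira coupling of 8 with prop-2-yn-1-ol (PdCl2(PPh3)2, CuI, Et3N) would give the enynol F7.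
- Mitsunobu reaction with 2-nitrobenzenesulfonylhydrazide (PPh3, DEAD, THF, −15 °C) gives the propargylic sulfonylhydrazine F8.
- On warming, F8 loses the sulfinic acid to give the propargylic diazene F9. This expels N2 in a retro-ene shift (Myers allene synthesis) to give the vinylallene ester F10.
- i-Bu2AlH gives the vinylallene allylic alcohol F11, and MnO2 gives 12.

**Step 11 (methylenation).**
- The basic ylide may enolise the hindered β,γ-unsaturated aldehyde. The C8=C17 bond could then drift into conjugation, or the C9 configuration could be lost.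
- The chemoselective hydroboration of step 13 also depends on the product of this step.
- The fallback avoids basic ylides and boranes altogether. It sets out from 13 and returns at 19, bypassing steps 11–13.
- Wittig reaction with the stabilised ylide Ph3P=CHC(O)CH3 (toluene, 80 °C) would give the (E)-enone F12.
- Conjugate reduction with [(Ph3P)CuH]6 (toluene, H2O) gives the methyl ketone F13 without touching the unactivated diene.
- Horner–Wadsworth–Emmons olefination with trimethyl phosphonoacetate and NaH (THF) gives 19. The E isomer is expected to predominate and the Z isomer would be removed by chromatography.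

## Further compounds

F1 | step 10 | (2E,7S,8E)-7-(TBDPS-oxymethyl)-9-iodo-3,7-dimethylnona-2,8-dienoic acid | I/C=C/[C@@](C)(CO[Si](c1ccccc1)(c1ccccc1)C(C)(C)C)CCC/C(C)=C/C(=O)O
F2 | step 10 | mixed anhydride of F1 with pivalic acid | I/C=C/[C@@](C)(CO[Si](c1ccccc1)(c1ccccc1)C(C)(C)C)CCC/C(C)=C/C(=O)OC(=O)C(C)(C)C
F3 | step 10 | (4R)-4-benzyl-3-[(2E,7S,8E)-7-(TBDPS-oxymethyl)-9-iodo-3,7-dimethylnona-2,8-dienoyl]-1,3-oxazolidin-2-one | I/C=C/[C@@](C)(CO[Si](c1ccccc1)(c1ccccc1)C(C)(C)C)CCC/C(C)=C/C(=O)N1[C@H](Cc2ccccc2)COC1=O
F4 | step 10 | (4R)-4-benzyl-3-[(2E,7S,8E)-7-(TBDPS-oxymethyl)-3,7-dimethyldodeca-2,8,10,11-tetraenoyl]-1,3-oxazolidin-2-one | C=C=C/C=C/[C@@](C)(CO[Si](c1ccccc1)(c1ccccc1)C(C)(C)C)CCC/C(C)=C/C(=O)N1[C@H](Cc2ccccc2)COC1=O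
F5 | step 10 | trans-decalin imide, (4S,5S,9R,10R), C11 acyl on (4R)-4-benzyl-1,3-oxazolidin-2-one | C=C1C=C[C@@H]2[C@@](C)(CO[Si](c3ccccc3)(c3ccccc3)C(C)(C)C)CCC[C@@]2(C)[C@@H]1C(=O)N1[C@H](Cc2ccccc2)COC1=O
F6 | step 10 | (4S,5S,9R,10R)-18-(TBDPS-oxy)-12,13,14,15,16-pentanorlabda-6,8(17)-dien-11-ol | C=C1C=C[C@@H]2[C@@](C)(CO[Si](c3ccccc3)(c3ccccc3)C(C)(C)C)CCC[C@@]2(C)[C@@H]1CO
F7 | step 9 | ethyl (2E,7S,8E)-7-(TBDPS-oxymethyl)-12-hydroxy-3,7-dimethyldodeca-2,8-dien-10-ynoate | OCC#C/C=C/[C@@](C)(CO[Si](c1ccccc1)(c1ccccc1)C(C)(C)C)CCC/C(C)=C/C(=O)OCC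
F8 | step 9 | N-propargylic 2-nitrobenzenesulfonylhydrazine derived from F7 | NN(CC#C/C=C/[C@@](C)(CO[Si](c1ccccc1)(c1ccccc1)C(C)(C)C)CCC/C(C)=C/C(=O)OCC)S(=O)(=O)c1ccccc1[N+](=O)[O-]
F9 | step 9 | propargylic diazene derived from F8 | N=NCC#C/C=C/[C@@](C)(CO[Si](c1ccccc1)(c1ccccc1)C(C)(C)C)CCC/C(C)=C/C(=O)OCC
F10 | step 9 | ethyl (2E,7S,8E)-7-(TBDPS-oxymethyl)-3,7-dimethyldodeca-2,8,10,11-tetraenoate | C=C=C/C=C/[C@@](C)(CO[Si](c1ccccc1)(c1ccccc1)C(C)(C)C)CCC/C(C)=C/C(=O)OCC
F11 | step 9 | (2E,7S,8E)-7-(TBDPS-oxymethyl)-3,7-dimethyldodeca-2,8,10,11-tetraen-1-ol | C=C=C/C=C/[C@@](C)(CO[Si](c1ccccc1)(c1ccccc1)C(C)(C)C)CCC/C(C)=C/CO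
F12 | step 11 | (4S,5S,9R,10S,11E)-18-(TBDPS-oxy)-14,15-dinorlabda-6,8(17),11-trien-13-one | C=C1C=C[C@@H]2[C@@](C)(CO[Si](c3ccccc3)(c3ccccc3)C(C)(C)C)CCC[C@@]2(C)[C@@H]1/C=C/C(C)=O
F13 | step 11 | (4S,5S,9R,10S)-18-(TBDPS-oxy)-14,15-dinorlabda-6,8(17)-dien-13-one | C=C1C=C[C@@H]2[C@@](C)(CO[Si](c3ccccc3)(c3ccccc3)C(C)(C)C)CCC[C@@]2(C)[C@@H]1CCC(C)=O
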